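**Retrosynthetic overview**

1. Target 29 ⇐ TIPS ether 28 ⇐ side-chain bond C22′–C23′ (chain carbons counted from the carbon on C2 of the chromene): one-flask 9-BBN hydroboration of the terminal diene of chromene polyene 21, then B-alkyl Suzuki–Miyaura coupling with the (E)-C14 alkenyl iodide 26.
2. Enabling feature: C22′ is one end of a CH2–CH2 bridge next to the C19′=C20′(Me) alkene, so C21′=C22′ can be carried as the only monosubstituted C=C of a 3-methyl-1,3-diene; C23′ is the CH of an E-trisubstituted alkene, available as an iodide from a terminal alkyne. Neither the benzene ring nor the 2H-pyran ring is touched.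
3. 26 ⇐ geranylacetone (alkyne formation, Zr-catalysed methylalumination/iodination). 21 ⇐ two earlier runs of the same hydroboration/coupling on chromene diene 11 with the bifunctional C10 iodo-triene 17 (from pent-4-yn-1-ol).
4. 11 ⇐ enal 10 ⇐ ring-closing metathesis of the aryl tertiary allyl ether 9 ⇐ Pd-catalysed asymmetric allylic O-alkylation (sets C2) of vinylphenol 4 with 8-oxogeranyl carbonate 8 (from geraniol).
5. Ring order: the benzene ring is bought (2,3-dimethylhydroquinone); the 2H-pyran ring is the only ring formed (step 8), after the C2 stereocentre (step 7) and before the chain is grown.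

Key step: step 18

Assumption: in step 7 the (R,R)-ligand is taken to give the (R)-ether; if the sense is opposite on this substrate, the (S,S)-ligand is used and nothing else changes.
Remark: all 2H-chromenes (10 onward) are kept from UV light, because photochemical 6π ring opening would racemise C2. Geraniol and geranylacetone are used as the pure E isomers.

**Route**

Step 1
Reactants: 1 2,3-dimethylbenzene-1,4-diol (2,3-dimethylhydroquinone)
Product: 2 2,3-dimethyl-4-[(triisopropylsilyl)oxy]phenol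
Conditions: TIPSCl (1.0 equiv), imidazole, DMF, 0 °C → rt
Reagents that add atoms: chlorotriisopropylsilane, CC(C)[Si](Cl)(C(C)C)C(C)C
Why: Silylation of one of the two equivalent phenols (statistical monoprotection; diol and bis-ether are separated and recycled) should give a base-stable, fluoride-labile aryl silyl ether.

Step 2
Reactants: 2 2,3-dimethyl-4-[(triisopropylsilyl)oxy]phenol
Product: 3 2-hydroxy-3,4-dimethyl-5-[(triisopropylsilyl)oxy]benzaldehyde
Conditions: MgCl2, Et3N, (CH2O)n, MeCN, 80 °C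
Reagents that add atoms: paraformaldehyde (as formaldehyde), C=O
Why: Casnati–Skattebøl ortho-formylation, in which the magnesium phenoxide directs hydroxymethylation to the only free ortho position and a second formaldehyde oxidises the benzylic alkoxide, should place the aldehyde next to the free OH (the future C4a).

Step 3
Reactants: 3 2-hydroxy-3,4-dimethyl-5-[(triisopropylsilyl)oxy]benzaldehyde
Product: 4 6-ethenyl-2,3-dimethyl-4-[(triisopropylsilyl)oxy]phenol
Conditions: Ph3PCH3Br (2.6 equiv), KHMDS (2.5 equiv), THF, 0 °C → rt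
Reagents that add atoms: methyltriphenylphosphonium bromide, C[P+](c1ccccc1)(c1ccccc1)c1ccccc1.[Br-]
Why: Wittig methylenation, with the first equivalent of ylide spent on the phenol, should give the ortho-vinylphenol while the hindered aryl silyl ether survives the non-nucleophilic base.

Step 4
Reactants: 5 geraniol, (2E)-3,7-dimethylocta-2,6-dien-1-ol
Product: 6 (2E)-3,7-dimethylocta-2,6-dien-1-yl methyl carbonate
Conditions: ClCO2Me, pyridine, CH2Cl2, 0 °C
Reagents that add atoms: methyl chloroformate, COC(=O)Cl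
Why: Acylation of the primary allylic alcohol gives the allylic carbonate that later serves as the π-allyl precursor and meanwhile deactivates the 2,3-alkene.

Step 5
Reactants: 6 (2E)-3,7-dimethylocta-2,6-dien-1-yl methyl carbonate
Product: 7 (2E,6E)-8-hydroxy-3,7-dimethylocta-2,6-dien-1-yl methyl carbonate
Conditions: SeO2 (cat.), t-BuOOH, salicylic acid (cat.), CH2Cl2, rt
Reagents that add atoms: tert-butyl hydroperoxide, CC(C)(C)OO (oxygen source; SeO2, O=[Se]=O, is the catalytic carrier)
Why: Sharpless-type catalytic SeO2 allylic oxidation (ene reaction, then [2,3]-shift) should hydroxylate the E-methyl group of the electron-rich terminal alkene only.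

Step 6
Reactants: 7 (2E,6E)-8-hydroxy-3,7-dimethylocta-2,6-dien-1-yl methyl carbonate
Product: 8 (2E,6E)-3,7-dimethyl-8-oxoocta-2,6-dien-1-yl methyl carbonate
Conditions: activated MnO2, CH2Cl2, rt
Reagents that add atoms: none
Why: MnO2 oxidation of the allylic alcohol should give the (E)-enal without touching the carbonate; the enal makes the 6,7-alkene inert to Pd and Ru in the next two steps.

Step 7
Reactants: 4 6-ethenyl-2,3-dimethyl-4-[(triisopropylsilyl)oxy]phenol; 8 (2E,6E)-3,7-dimethyl-8-oxoocta-2,6-dien-1-yl methyl carbonate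
Product: 9 (2E,6R)-6-{2-ethenyl-5,6-dimethyl-4-[(triisopropylsilyl)oxy]phenoxy}-2,6-dimethylocta-2,7-dienal
Conditions: Pd2(dba)3·CHCl3 (2 mol %), (R,R)-DACH-phenyl Trost ligand (6 mol %), CH2Cl2, 0 °C → rt, stopped at full conversion
Reagents that add atoms: none
Why: Trost asymmetric allylic alkylation, in which Pd(0) ionises the carbonate and the phenoxide attacks the more substituted terminus of the (E)-derived π-allyl complex inside the chiral pocket, should give the branched tertiary ether, the ligand-controlled face of attack setting C6 as R.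

Step 8
Reactants: 9 (2E,6R)-6-{2-ethenyl-5,6-dimethyl-4-[(triisopropylsilyl)oxy]phenoxy}-2,6-dimethylocta-2,7-dienal
Product: 10 (2E)-2-methyl-5-{(2R)-2,7,8-trimethyl-6-[(triisopropylsilyl)oxy]-2H-chromen-2-yl}pent-2-enal
Conditions: Grubbs second-generation catalyst (3 mol %), CH2Cl2 (0.005 M), 40 °C
Reagents that add atoms: none
Why: Ring-closing metathesis of the styrene and the vinyl group on the quaternary carbon should close the six-membered 2H-pyran ring with loss of ethene; the trisubstituted enal is inert and the C–O stereocentre is not touched.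

Step 9
Reactants: 10 (2E)-2-methyl-5-{(2R)-2,7,8-trimethyl-6-[(triisopropylsilyl)oxy]-2H-chromen-2-yl}pent-2-enal
Product: 11 (2R)-2,7,8-trimethyl-2-[(3E)-4-methylhexa-3,5-dien-1-yl]-6-[(triisopropylsilyl)oxy]-2H-chromene
Conditions: Ph3PCH3Br, KHMDS, THF, −78 → 0 °C
Reagents that add atoms: methyltriphenylphosphonium bromide, C[P+](c1ccccc1)(c1ccccc1)c1ccccc1.[Br-]
Why: Wittig methylenation of the enal (1,2-addition) should give the terminal 3-methyl-1,3-diene with the E geometry retained.

Step 10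
Reactants: 12 pent-4-yn-1-ol
Product: 14 (4E)-5-iodo-4-methylpent-4-en-1-ol, via alkenylalane 13 (not isolated)
Conditions: Me3Al (3 equiv), Cp2ZrCl2 (0.25 equiv), CH2Cl2, 0 °C → rt; then I2, THF, −30 → 0 °C
Reagents that add atoms: trimethylaluminium, C[Al](C)C; iodine, II
Why: Negishi Zr-catalysed methylalumination (syn addition, methyl to the internal carbon) followed by iodinolysis with retention should give the E-alkenyl iodide.

Step 11
Reactants: 14 (4E)-5-iodo-4-methylpent-4-en-1-ol
Product: 15 (4E)-5-iodo-4-methylpent-4-enal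
Conditions: Dess–Martin periodinane, CH2Cl2, 0 °C → rt
Reagents that add atoms: none
Why: Dess–Martin oxidation of the primary alcohol is mild enough to leave the alkenyl iodide and its geometry intact.

Step 12
Reactants: 15 (4E)-5-iodo-4-methylpent-4-enal
Product: 16 (2E,6E)-7-iodo-2,6-dimethylhepta-2,6-dienal
Conditions: Ph3P=C(CH3)CHO, toluene, 80 °C
Reagents that add atoms: 2-(triphenylphosphoranylidene)propanal, CC(C=O)=P(c1ccccc1)(c1ccccc1)c1ccccc1
Why: Wittig olefination with the stabilised formyl ylide should give the (E)-α-methyl enal selectively.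

Step 13
Reactants: 16 (2E,6E)-7-iodo-2,6-dimethylhepta-2,6-dienal
Product: 17 (1E,5E)-1-iodo-2,6-dimethylocta-1,5,7-triene
Conditions: Ph3PCH3Br, KHMDS, THF, −78 → 0 °C
Reagents that add atoms: methyltriphenylphosphonium bromide, C[P+](c1ccccc1)(c1ccccc1)c1ccccc1.[Br-]
Why: Wittig methylenation of the enal should give the bifunctional linchpin, an alkenyl iodide at one end and a 3-methyl-1,3-diene at the other.

Step 14
Reactants: 11 (2R)-2,7,8-trimethyl-2-[(3E)-4-methylhexa-3,5-dien-1-yl]-6-[(triisopropylsilyl)oxy]-2H-chromene; 17 (1E,5E)-1-iodo-2,6-dimethylocta-1,5,7-triene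
Product: 19 (2R)-2,7,8-trimethyl-2-[(3E,7E,11E)-4,8,12-trimethyltetradeca-3,7,11,13-tetraen-1-yl]-6-[(triisopropylsilyl)oxy]-2H-chromene, via alkylborane 18 (not isolated)
Conditions: 9-BBN, THF, 0 °C → rt; then 3 M aq K3PO4; 17, PdCl2(dppf)·CH2Cl2 (5 mol %), AsPh3, DMF, rt
Reagents that add atoms: none
Why: One-flask 9-BBN hydroboration/B-alkyl Suzuki–Miyaura coupling, in which 9-BBN should add only to the monosubstituted vinyl end of the diene and Pd/dppf couples the primary borate with the alkenyl iodide with retention, while the diene of 17 survives because excess borane is destroyed by the base before 17 is added.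

Step 15
Reactants: 19 (2R)-2,7,8-trimethyl-2-[(3E,7E,11E)-4,8,12-trimethyltetradeca-3,7,11,13-tetraen-1-yl]-6-[(triisopropylsilyl)oxy]-2H-chromene; 17 (1E,5E)-1-iodo-2,6-dimethylocta-1,5,7-triene
Product: 21 (2R)-2,7,8-trimethyl-2-[(3E,7E,11E,15E,19E)-4,8,12,16,20-pentamethyldocosa-3,7,11,15,19,21-hexaen-1-yl]-6-[(triisopropylsilyl)oxy]-2H-chromene, via alkylborane 20 (not isolated)
Conditions: 9-BBN, THF, 0 °C → rt; then 3 M aq K3PO4; 17, PdCl2(dppf)·CH2Cl2 (5 mol %), AsPh3, DMF, rt
Reagents that add atoms: none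
Why: A second run of the hydroboration/B-alkyl Suzuki–Miyaura operation of step 14 should add two more E-configured isoprene units and regenerate the terminal diene.

Step 16
Reactants: 22 (5E)-6,10-dimethylundeca-5,9-dien-2-one (geranylacetone)
Product: 24 (5E)-6,10-dimethylundeca-5,9-dien-1-yne, via enol phosphate 23 (not isolated)
Conditions: LDA (1.05 equiv), THF, −78 °C; ClP(O)(OEt)2, −78 °C → rt; then LDA (2.3 equiv), −78 °C → rt
Reagents that add atoms: none
Why: Negishi one-pot conversion of a methyl ketone into a terminal alkyne (kinetic methyl enolate, enol phosphate, LDA-induced elimination) should leave the 5E alkene untouched.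

Step 17
Reactants: 24 (5E)-6,10-dimethylundeca-5,9-dien-1-yne
Product: 26 (1E,5E)-1-iodo-2,6,10-trimethylundeca-1,5,9-triene, via alkenylalane 25 (not isolated)
Conditions: Me3Al (2 equiv), Cp2ZrCl2 (0.2 equiv), CH2Cl2, rt; then I2, THF, −30 → 0 °C
Reagents that add atoms: trimethylaluminium, C[Al](C)C; iodine, II
Why: Negishi Zr-catalysed methylalumination/iodinolysis should install the methyl group and the E-alkenyl iodide in one operation by syn addition and retention.

Step 18
Reactants: 21 (2R)-2,7,8-trimethyl-2-[(3E,7E,11E,15E,19E)-4,8,12,16,20-pentamethyldocosa-3,7,11,15,19,21-hexaen-1-yl]-6-[(triisopropylsilyl)oxy]-2H-chromene; 26 (1E,5E)-1-iodo-2,6,10-trimethylundeca-1,5,9-triene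
Product: 28 (2R)-2,7,8-trimethyl-2-[(3E,7E,11E,15E,19E,23E,27E)-4,8,12,16,20,24,28,32-octamethyltritriaconta-3,7,11,15,19,23,27,31-octaen-1-yl]-6-[(triisopropylsilyl)oxy]-2H-chromene, via alkylborane 27 (not isolated)
Conditions: 9-BBN, THF, 0 °C → rt; then 3 M aq K3PO4; 26, PdCl2(dppf)·CH2Cl2 (5 mol %), AsPh3, DMF, rt, degassed, dark
Reagents that add atoms: none
Why: 9-BBN should add anti-Markovnikov to the only monosubstituted C=C of 21 (C21′=C22′), placing boron on C22′ and leaving the C19′=C20′ alkene untouched; the borate formed from borane 27 and base then transmetalates to the alkenyl-Pd(II) iodide formed from 26 with retention, and reductive elimination forms C22′–C23′ faster than β-hydride elimination on the wide-bite-angle dppf complex. The closest known reaction type is the one-flask hydroboration/B-alkyl Suzuki–Miyaura coupling of 4-methyl-1,3-dienes (homogeranyl-type boranes) with (E)-alkenyl iodides in polyprenoid synthesis, the same operation as steps 14 and 15. No ring is closed and no stereocentre is created; the E geometry of C23′=C24′ comes from 26 and that of C19′=C20′ from the diene, both with retention, and C2 is remote and unaffected. The selectivity needed is site selectivity of the hydroboration among seven C=C bonds, secured because 21 has exactly one monosubstituted alkene, the others being trisubstituted or the cis-disubstituted conjugated ring alkene, which 9-BBN is known to attack far more slowly. Chemoselectivity at palladium is secured by the single C(sp2)–I bond and by working at room temperature, where the allylic aryl ether of the pyran ring and the aryl silyl ether should not be ionised or hydrolysed.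

Step 19
Reactants: 28 (2R)-2,7,8-trimethyl-2-[(3E,7E,11E,15E,19E,23E,27E)-4,8,12,16,20,24,28,32-octamethyltritriaconta-3,7,11,15,19,23,27,31-octaen-1-yl]-6-[(triisopropylsilyl)oxy]-2H-chromene
Product: 29 plastochromenol-8, (2R)-2,7,8-trimethyl-2-[(3E,7E,11E,15E,19E,23E,27E)-4,8,12,16,20,24,28,32-octamethyltritriaconta-3,7,11,15,19,23,27,31-octaen-1-yl]-2H-chromen-6-ol
Conditions: TBAF (1.2 equiv), AcOH (1.2 equiv), THF, 0 °C, argon, dark
Reagents that add atoms: none
Why: Fluoride cleavage of the aryl silyl ether, buffered with acetic acid so that the electron-rich phenol stays protonated, needs neither acid strong enough to cyclise the polyene nor hydrogenation.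

**Compound list**

1 | 2,3-dimethylbenzene-1,4-diol (2,3-dimethylhydroquinone) | Cc1c(O)ccc(O)c1C | starting material
2 | 2,3-dimethyl-4-[(triisopropylsilyl)oxy]phenol | Cc1c(O)ccc(O[Si](C(C)C)(C(C)C)C(C)C)c1C | intermediate
3 | 2-hydroxy-3,4-dimethyl-5-[(triisopropylsilyl)oxy]benzaldehyde | O=Cc1cc(O[Si](C(C)C)(C(C)C)C(C)C)c(C)c(C)c1O | intermediate
4 | 6-ethenyl-2,3-dimethyl-4-[(triisopropylsilyl)oxy]phenol | C=Cc1cc(O[Si](C(C)C)(C(C)C)C(C)C)c(C)c(C)c1O | intermediate
5 | geraniol, (2E)-3,7-dimethylocta-2,6-dien-1-ol | CC(C)=CCC/C(C)=C/CO | starting material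
6 | (2E)-3,7-dimethylocta-2,6-dien-1-yl methyl carbonate | CC(C)=CCC/C(C)=C/COC(=O)OC | intermediate
7 | (2E,6E)-8-hydroxy-3,7-dimethylocta-2,6-dien-1-yl methyl carbonate | OC/C(C)=C/CC/C(C)=C/COC(=O)OC | intermediate
8 | (2E,6E)-3,7-dimethyl-8-oxoocta-2,6-dien-1-yl methyl carbonate | O=C/C(C)=C/CC/C(C)=C/COC(=O)OC | intermediate
9 | (2E,6R)-6-{2-ethenyl-5,6-dimethyl-4-[(triisopropylsilyl)oxy]phenoxy}-2,6-dimethylocta-2,7-dienal | O=C/C(C)=C/CC[C@](C)(C=C)Oc1c(C=C)cc(O[Si](C(C)C)(C(C)C)C(C)C)c(C)c1C | intermediate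
10 | (2E)-2-methyl-5-{(2R)-2,7,8-trimethyl-6-[(triisopropylsilyl)oxy]-2H-chromen-2-yl}pent-2-enal | O=C/C(C)=C/CC[C@]1(C)C=Cc2cc(O[Si](C(C)C)(C(C)C)C(C)C)c(C)c(C)c2O1 | intermediate
11 | (2R)-2,7,8-trimethyl-2-[(3E)-4-methylhexa-3,5-dien-1-yl]-6-[(triisopropylsilyl)oxy]-2H-chromene | C=C/C(C)=C/CC[C@]1(C)C=Cc2cc(O[Si](C(C)C)(C(C)C)C(C)C)c(C)c(C)c2O1 | intermediate
12 | pent-4-yn-1-ol | C#CCCCO | starting material
13 | alkenylalane: dimethyl[(1E)-5-(dimethylalumanyloxy)-2-methylpent-1-en-1-yl]alumane | C[Al](C)OCCC/C(C)=C/[Al](C)C | intermediate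
14 | (4E)-5-iodo-4-methylpent-4-en-1-ol | OCCC/C(C)=C/I | intermediate
15 | (4E)-5-iodo-4-methylpent-4-enal | O=CCC/C(C)=C/I | intermediate
16 | (2E,6E)-7-iodo-2,6-dimethylhepta-2,6-dienal | O=C/C(C)=C/CC/C(C)=C/I | intermediate
17 | (1E,5E)-1-iodo-2,6-dimethylocta-1,5,7-triene | C=C/C(C)=C/CC/C(C)=C/I | intermediate
18 | alkylborane: 9-[(3E)-3-methyl-6-{(2R)-2,7,8-trimethyl-6-[(triisopropylsilyl)oxy]-2H-chromen-2-yl}hex-3-en-1-yl]-9-borabicyclo[3.3.1]nonane | B1(CC/C(C)=C/CC[C@]2(C)C=Cc3cc(O[Si](C(C)C)(C(C)C)C(C)C)c(C)c(C)c3O2)C2CCCC1CCC2 | intermediate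
19 | (2R)-2,7,8-trimethyl-2-[(3E,7E,11E)-4,8,12-trimethyltetradeca-3,7,11,13-tetraen-1-yl]-6-[(triisopropylsilyl)oxy]-2H-chromene | C=C/C(C)=C/CC/C(C)=C/CC/C(C)=C/CC[C@]1(C)C=Cc2cc(O[Si](C(C)C)(C(C)C)C(C)C)c(C)c(C)c2O1 | intermediate
20 | alkylborane: 9-[(3E,7E,11E)-3,7,11-trimethyl-14-{(2R)-2,7,8-trimethyl-6-[(triisopropylsilyl)oxy]-2H-chromen-2-yl}tetradeca-3,7,11-trien-1-yl]-9-borabicyclo[3.3.1]nonane | B1(CC/C(C)=C/CC/C(C)=C/CC/C(C)=C/CC[C@]2(C)C=Cc3cc(O[Si](C(C)C)(C(C)C)C(C)C)c(C)c(C)c3O2)C2CCCC1CCC2 | intermediate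
21 | (2R)-2,7,8-trimethyl-2-[(3E,7E,11E,15E,19E)-4,8,12,16,20-pentamethyldocosa-3,7,11,15,19,21-hexaen-1-yl]-6-[(triisopropylsilyl)oxy]-2H-chromene | C=C/C(C)=C/CC/C(C)=C/CC/C(C)=C/CC/C(C)=C/CC/C(C)=C/CC[C@]1(C)C=Cc2cc(O[Si](C(C)C)(C(C)C)C(C)C)c(C)c(C)c2O1 | intermediate
22 | (5E)-6,10-dimethylundeca-5,9-dien-2-one (geranylacetone) | CC(C)=CCC/C(C)=C/CCC(C)=O | starting material
23 | enol phosphate: diethyl (5E)-6,10-dimethylundeca-1,5,9-trien-2-yl phosphate | CC(C)=CCC/C(C)=C/CCC(=C)OP(=O)(OCC)OCC | intermediate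
24 | (5E)-6,10-dimethylundeca-5,9-dien-1-yne | CC(C)=CCC/C(C)=C/CCC#C | intermediate
25 | alkenylalane: dimethyl[(1E,5E)-2,6,10-trimethylundeca-1,5,9-trien-1-yl]alumane | CC(C)=CCC/C(C)=C/CC/C(C)=C/[Al](C)C | intermediate
26 | (1E,5E)-1-iodo-2,6,10-trimethylundeca-1,5,9-triene | CC(C)=CCC/C(C)=C/CC/C(C)=C/I | intermediate
27 | alkylborane: 9-[(3E,7E,11E,15E,19E)-3,7,11,15,19-pentamethyl-22-{(2R)-2,7,8-trimethyl-6-[(triisopropylsilyl)oxy]-2H-chromen-2-yl}docosa-3,7,11,15,19-pentaen-1-yl]-9-borabicyclo[3.3.1]nonane | B1(CC/C(C)=C/CC/C(C)=C/CC/C(C)=C/CC/C(C)=C/CC/C(C)=C/CC[C@]2(C)C=Cc3cc(O[Si](C(C)C)(C(C)C)C(C)C)c(C)c(C)c3O2)C2CCCC1CCC2 | intermediate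
28 | (2R)-2,7,8-trimethyl-2-[(3E,7E,11E,15E,19E,23E,27E)-4,8,12,16,20,24,28,32-octamethyltritriaconta-3,7,11,15,19,23,27,31-octaen-1-yl]-6-[(triisopropylsilyl)oxy]-2H-chromene | CC(C)=CCC/C(C)=C/CC/C(C)=C/CC/C(C)=C/CC/C(C)=C/CC/C(C)=C/CC/C(C)=C/CC/C(C)=C/CC[C@]1(C)C=Cc2cc(O[Si](C(C)C)(C(C)C)C(C)C)c(C)c(C)c2O1 | intermediate
29 | plastochromenol-8, (2R)-2,7,8-trimethyl-2-[(3E,7E,11E,15E,19E,23E,27E)-4,8,12,16,20,24,28,32-octamethyltritriaconta-3,7,11,15,19,23,27,31-octaen-1-yl]-2H-chromen-6-ol | CC(C)=CCC/C(C)=C/CC/C(C)=C/CC/C(C)=C/CC/C(C)=C/CC/C(C)=C/CC/C(C)=C/CC/C(C)=C/CC[C@]1(C)C=Cc2cc(O)c(C)c(C)c2O1 | target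

**Summary**

Total step count: 19. Longest linear sequence: 10 steps (5 → 6 → 7 → 8 → 9 → 10 → 11 → 19 → 21 → 28 → 29).

Steps most likely to fail:

Step 7. The phenoxide of 4 is flanked by a methyl and a vinyl group, so attack at the tertiary allyl terminus may become slower than attack at the primary terminus and than re-ionisation of the product ether; regio- and enantiocontrol would then erode. The fallback leaves asymmetric catalysis and makes the pyran ring by the classical propargyl ether route followed by resolution. It sets out from 2 and comes back at 10. Commercial racemic dehydrolinalool is oxidised at its E-methyl group (SeO2, dioxane, 80 °C) to (2E)-6-hydroxy-2,6-dimethyloct-2-en-7-ynal F1. Its trifluoroacetate, made in the flask (TFAA, DBU), etherifies phenol 2 under CuCl2 catalysis (MeCN, 0 °C) to the aryl propargyl ether (2E)-6-{2,3-dimethyl-4-[(triisopropylsilyl)oxy]phenoxy}-2,6-dimethyloct-2-en-7-ynal F2. Heating (xylene, 140 °C) should bring about aromatic Claisen rearrangement, 1,5-hydrogen shift and oxa-6π electrocyclisation to the racemic chromene enal F3, which is resolved by preparative chiral SFC to give 10.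

Step 18. The hydroboration has to stop at one of seven C=C bonds, and the long lipophilic borate must transmetalate before it is protonated; incomplete site selection or protodeboronation would give hydrocarbon homologues that are hard to separate from 28. The fallback changes the nucleophile to zinc and allows purification at a polar intermediate. It sets out from 21 and comes back at 28. Hydroboration of 21 with 9-BBN and oxidation with NaBO3 gives the homoallylic alcohol (3E,7E,11E,15E,19E)-3,7,11,15,19-pentamethyl-22-{(2R)-2,7,8-trimethyl-6-[(triisopropylsilyl)oxy]-2H-chromen-2-yl}docosa-3,7,11,15,19-pentaen-1-ol F4, which is purified on silica. I2, PPh3 and imidazole convert it into the primary iodide F5. Iodine–lithium exchange (t-BuLi, Et2O, −78 °C) and ZnBr2 give the homoallylzinc bromide F6, which is coupled with 26 under Pd(PPh3)4 catalysis in THF (Negishi alkenyl–alkyl coupling) to give 28.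

Step 14. The iodide 17 carries a free conjugated diene, which under Pd(0) and base may be consumed by hydropalladation or Heck-type oligomerisation before or after the coupling. The fallback masks the diene as the enal during the coupling. It sets out from 11 and 16 and comes back at 19. Borane 18 from 11 is coupled under the same conditions with the iodo-enal 16 to give (2E,6E,10E)-2,6,10-trimethyl-13-{(2R)-2,7,8-trimethyl-6-[(triisopropylsilyl)oxy]-2H-chromen-2-yl}trideca-2,6,10-trienal F7, and Wittig methylenation (Ph3PCH3Br, KHMDS) then gives 19. The same two-step cycle can replace step 15.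

**Further compounds**

F1 | step 7 | (2E)-6-hydroxy-2,6-dimethyloct-2-en-7-ynal (racemic) | O=C/C(C)=C/CCC(C)(O)C#C
F2 | step 7 | (2E)-6-{2,3-dimethyl-4-[(triisopropylsilyl)oxy]phenoxy}-2,6-dimethyloct-2-en-7-ynal (racemic) | O=C/C(C)=C/CCC(C)(C#C)Oc1ccc(O[Si](C(C)C)(C(C)C)C(C)C)c(C)c1C
F3 | step 7 | (2E)-2-methyl-5-{2,7,8-trimethyl-6-[(triisopropylsilyl)oxy]-2H-chromen-2-yl}pent-2-enal (racemic 10) | O=C/C(C)=C/CCC1(C)C=Cc2cc(O[Si](C(C)C)(C(C)C)C(C)C)c(C)c(C)c2O1
F4 | step 18 | (3E,7E,11E,15E,19E)-3,7,11,15,19-pentamethyl-22-{(2R)-2,7,8-trimethyl-6-[(triisopropylsilyl)oxy]-2H-chromen-2-yl}docosa-3,7,11,15,19-pentaen-1-ol | OCC/C(C)=C/CC/C(C)=C/CC/C(C)=C/CC/C(C)=C/CC/C(C)=C/CC[C@]1(C)C=Cc2cc(O[Si](C(C)C)(C(C)C)C(C)C)c(C)c(C)c2O1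
F5 | step 18 | (2R)-2-[(3E,7E,11E,15E,19E)-22-iodo-4,8,12,16,20-pentamethyldocosa-3,7,11,15,19-pentaen-1-yl]-2,7,8-trimethyl-6-[(triisopropylsilyl)oxy]-2H-chromene | ICC/C(C)=C/CC/C(C)=C/CC/C(C)=C/CC/C(C)=C/CC/C(C)=C/CC[C@]1(C)C=Cc2cc(O[Si](C(C)C)(C(C)C)C(C)C)c(C)c(C)c2O1
F6 | step 18 | bromo[(3E,7E,11E,15E,19E)-3,7,11,15,19-pentamethyl-22-{(2R)-2,7,8-trimethyl-6-[(triisopropylsilyl)oxy]-2H-chromen-2-yl}docosa-3,7,11,15,19-pentaen-1-yl]zinc | Br[Zn]CC/C(C)=C/CC/C(C)=C/CC/C(C)=C/CC/C(C)=C/CC/C(C)=C/CC[C@]1(C)C=Cc2cc(O[Si](C(C)C)(C(C)C)C(C)C)c(C)c(C)c2O1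
F7 | step 14 | (2E,6E,10E)-2,6,10-trimethyl-13-{(2R)-2,7,8-trimethyl-6-[(triisopropylsilyl)oxy]-2H-chromen-2-yl}trideca-2,6,10-trienal | O=C/C(C)=C/CC/C(C)=C/CC/C(C)=C/CC[C@]1(C)C=Cc2cc(O[Si](C(C)C)(C(C)C)C(C)C)c(C)c(C)c2O1
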